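**Retrosynthetic overview**
- The strategy rests on C4 of ring C. It is a ketone carbon whose only carbon neighbours are C4a of ring A (flanked by the oxygen-bearing C5 and C8a) and C3, the carbon that holds ring B. C4 can therefore enter as carbon monoxide between an A-ring aryl iodide and a B-ring benzylic metal.
- Ring C is opened at O1–C2 and C2=C3 (C2 from DMF dimethyl acetal) to a 2-hydroxydeoxybenzoin. This is cut at C4a–C4 and C4–C3 into iodide 9, CO and benzylzinc chloride 18.
- Iodide 9 comes from phloroglucinol: TIPS on one oxygen, MOM on two, lithiation between the MOM ethers and prenylation (future C6). The freed phenol is then iodinated at one of two mirror-related ortho carbons and resilylated, which marks O1 (TIPS) against O5 and O7 (MOM).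
- Zinc reagent 18 comes from 2,4-dihydroxybenzaldehyde: 4-O-MOM, 2-O-Me, reduction, lithiation at C3' between the two ethers with prenylation, chloride formation, zinc insertion.
- Rings A and B are bought in. Ring C is the only ring made; it closes at step 15, after the coupling and before the MOM ethers are removed.

Key step: step 13

Remark: isoflavone numbering is used (O1, C2–C8a, ring B primed) and prenyl means 3-methylbut-2-enyl. The target has no stereocentre and no configurationally defined double bond. Reagent 18 is drawn as the simple benzylzinc chloride, although it is present in THF as its LiCl complex and is used as a titrated solution.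

**Step 1**
Reactants: 1 phloroglucinol (anhydrous, 3 equiv)
Product: 2 5-(triisopropylsilyloxy)benzene-1,3-diol
Conditions: TIPSCl (1 equiv), imidazole, DMF, 0 °C → rt
Reagents that add atoms: chlorotriisopropylsilane (TIPSCl), CC(C)[Si](Cl)(C(C)C)C(C)C
Why: Imidazole-promoted silylation of one of three equivalent phenols, in which the excess of cheap 1 over TIPSCl favours the mono-ether and unreacted 1 is washed out with water.

**Step 2**
Reactants: 2 5-(triisopropylsilyloxy)benzene-1,3-diol
Product: 3 [3,5-bis(methoxymethoxy)phenoxy]triisopropylsilane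
Conditions: MOMCl (2.5 equiv), i-Pr2NEt, CH2Cl2, 0 °C → rt
Reagents that add atoms: chloromethyl methyl ether (MOMCl), COCCl
Why: Williamson-type O-alkylation of both remaining phenols with an amine base, conditions under which an aryl TIPS ether neither migrates nor cleaves.

**Step 3**
Reactants: 3 [3,5-bis(methoxymethoxy)phenoxy]triisopropylsilane; 4 prenyl bromide (1-bromo-3-methylbut-2-ene)
Product: 6 [3,5-bis(methoxymethoxy)-4-(3-methylbut-2-enyl)phenoxy]triisopropylsilane, via C4-aryllithium 5 (not isolated)
Conditions: n-BuLi (1.1 equiv), THF, 0 °C; then CuBr·SMe2 (10 mol %), 4, −78 °C → rt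
Reagents that add atoms: none
Why: Directed ortho-metalation, because the C4 proton lies between two chelating MOM ethers while the other two ring protons are shielded by the TIPS group, and the aryllithium then takes up the allylic bromide at its primary carbon (copper-catalysed SN2 allylation).

**Step 4**
Reactants: 6 [3,5-bis(methoxymethoxy)-4-(3-methylbut-2-enyl)phenoxy]triisopropylsilane
Product: 7 3,5-bis(methoxymethoxy)-4-(3-methylbut-2-enyl)phenol
Conditions: TBAF, AcOH, THF, 0 °C
Reagents that add atoms: none
Why: Fluoride cleavage of the aryl silyl ether frees the phenol, because a second lithiation next to the bulky OTIPS group would be slow and would compete with removal of the benzylic–allylic CH2 protons, so iodine is better introduced by electrophilic substitution of the phenol.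

**Step 5**
Reactants: 7 3,5-bis(methoxymethoxy)-4-(3-methylbut-2-enyl)phenol
Product: 8 2-iodo-3,5-bis(methoxymethoxy)-4-(3-methylbut-2-enyl)phenol
Conditions: I2 (1.0 equiv), NaHCO3, THF/H2O, 0 °C
Reagents that add atoms: iodine, II
Why: Electrophilic aromatic iodination of a phenol(ate), in which the two free ring carbons are equivalent through the C1···C4 mirror plane and activated by all three oxygens, so the ring should outrun the trisubstituted alkene (its neighbouring oxygens are blocked as MOM ethers against iodoetherification) and one equivalent of iodine limits diiodination.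

**Step 6**
Reactants: 8 2-iodo-3,5-bis(methoxymethoxy)-4-(3-methylbut-2-enyl)phenol
Product: 9 [2-iodo-3,5-bis(methoxymethoxy)-4-(3-methylbut-2-enyl)phenoxy]triisopropylsilane
Conditions: TIPSCl, imidazole, DMAP (cat.), DMF, rt
Reagents that add atoms: chlorotriisopropylsilane (TIPSCl), CC(C)[Si](Cl)(C(C)C)C(C)C
Why: Standard phenol silylation that puts the fluoride-labile group on the oxygen next to iodine (future O1), while the oxygens that become O5 and O7 stay as MOM ethers.

**Step 7**
Reactants: 10 2,4-dihydroxybenzaldehyde
Product: 11 2-hydroxy-4-(methoxymethoxy)benzaldehyde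
Conditions: MOMCl (1.05 equiv), i-Pr2NEt, CH2Cl2, 0 °C → rt
Reagents that add atoms: chloromethyl methyl ether (MOMCl), COCCl
Why: Chemoselective O-alkylation, since the 2-OH is held in a hydrogen bond to the aldehyde and one equivalent of MOMCl goes to the freer, more acidic 4-OH.

**Step 8**
Reactants: 11 2-hydroxy-4-(methoxymethoxy)benzaldehyde
Product: 12 2-methoxy-4-(methoxymethoxy)benzaldehyde
Conditions: MeI, K2CO3, DMF, rt
Reagents that add atoms: iodomethane, CI
Why: Williamson ether synthesis on the remaining chelated phenol with a small, reactive electrophile in a polar aprotic solvent.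

**Step 9**
Reactants: 12 2-methoxy-4-(methoxymethoxy)benzaldehyde
Product: 13 [2-methoxy-4-(methoxymethoxy)phenyl]methanol
Conditions: NaBH4, MeOH, 0 °C
Reagents that add atoms: none
Why: Borohydride reduction of an aromatic aldehyde, to which the methyl and MOM ethers are inert.

**Step 10**
Reactants: 13 [2-methoxy-4-(methoxymethoxy)phenyl]methanol; 4 prenyl bromide
Product: 15 [2-methoxy-4-(methoxymethoxy)-3-(3-methylbut-2-enyl)phenyl]methanol, via O,C3-dilithio species 14 (not isolated)
Conditions: n-BuLi (2.1 equiv), THF, −20 → 0 °C; then CuBr·SMe2 (10 mol %), 4 (1.05 equiv), −78 → 0 °C; aq. work-up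
Reagents that add atoms: none
Why: Directed ortho-metalation of the lithium benzyl alkoxide, in which the second equivalent of base removes the proton flanked by OMe and OMOM (cooperative 1,3-directing groups) and the aryl carbanion, far more nucleophilic than the lithium alkoxide, is allylated at the primary carbon of 4.

**Step 11**
Reactants: 15 [2-methoxy-4-(methoxymethoxy)-3-(3-methylbut-2-enyl)phenyl]methanol
Product: 17 1-(chloromethyl)-2-methoxy-4-(methoxymethoxy)-3-(3-methylbut-2-enyl)benzene, via benzylic mesylate 16 (not isolated)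
Conditions: MsCl, Et3N, THF, −10 °C; then LiCl (3 equiv) in DMF, 0 °C; cold NaHCO3 work-up, used at once
Reagents that add atoms: lithium chloride, [Li+].[Cl-]
Why: Mesylation followed by chloride displacement at an activated benzylic carbon in a basic, HCl-free medium, which spares the MOM ether and the prenyl alkene.

**Step 12**
Reactants: 17 1-(chloromethyl)-2-methoxy-4-(methoxymethoxy)-3-(3-methylbut-2-enyl)benzene
Product: 18 [2-methoxy-4-(methoxymethoxy)-3-(3-methylbut-2-enyl)benzyl]zinc chloride (THF solution, titrated with iodine)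
Conditions: Zn dust (2 equiv), LiCl (1.5 equiv), THF, 0 → 25 °C
Reagents that add atoms: zinc, [Zn]
Why: LiCl-assisted direct insertion of zinc into a benzylic C–Cl bond, where LiCl solubilises the organozinc from the metal surface so that insertion runs at room temperature with little Wurtz-type dimerisation and leaves the ethers and alkene untouched.

**Step 13**
Reactants: 9 [2-iodo-3,5-bis(methoxymethoxy)-4-(3-methylbut-2-enyl)phenoxy]triisopropylsilane; 18 [2-methoxy-4-(methoxymethoxy)-3-(3-methylbut-2-enyl)benzyl]zinc chloride (1.8 equiv)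
Product: 19 1-[4,6-bis(methoxymethoxy)-5-(3-methylbut-2-enyl)-2-(triisopropylsilyloxy)phenyl]-2-[2-methoxy-4-(methoxymethoxy)-3-(3-methylbut-2-enyl)phenyl]ethanone
Conditions: PdCl2(IPr)(3-chloropyridine) (5 mol %; IPr = 1,3-bis(2,6-diisopropylphenyl)imidazol-2-ylidene), CO (5 bar), THF/NMP 3:1, 50 °C
Reagents that add atoms: carbon monoxide, [C-]#[O+]
Why: The organozinc reduces the divalent palladium precatalyst to zerovalent palladium, which inserts into the C–I bond of 9; migratory insertion of CO gives the aroylpalladium iodide, 18 transfers its benzyl group to palladium, and reductive elimination releases the ketone, so that C4a–C4 and C4–C3 form in one operation. The closest known reaction type is the carbonylative Negishi coupling of aryl iodides with benzylic zinc halides to give deoxybenzoins, and strongly donating carbene-ligated palladium is the catalyst class used for carbonylative coupling of 2,6-disubstituted aryl iodides. No ring is closed and no stereocentre is created. The step needs carbonylative rather than direct coupling: the two ortho oxygen substituents hinder transmetalation at the arylpalladium stage, the electron-rich aryl group migrates readily to CO, and the CO pressure suppresses decarbonylation. Regiochemistry is fixed by the iodine position, so the acyl carbon lands between the silylated oxygen (future O1) and a MOM-protected oxygen (future O5). The neutral medium leaves both prenyl groups, the three MOM ethers and the silyl ether intact, which an acid-mediated acylation of ring A would not.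

**Step 14**
Reactants: 19 the TIPS-protected deoxybenzoin
Product: 20 1-[2-hydroxy-4,6-bis(methoxymethoxy)-5-(3-methylbut-2-enyl)phenyl]-2-[2-methoxy-4-(methoxymethoxy)-3-(3-methylbut-2-enyl)phenyl]ethanone
Conditions: TBAF, AcOH, THF, 0 °C
Reagents that add atoms: none
Why: Fluoride cleavage of the aryl silyl ether, buffered with acetic acid to avoid enolate chemistry at the acidic CH2, frees only the oxygen that becomes O1 because MOM ethers do not respond to fluoride.

**Step 15**
Reactants: 20 the 2-hydroxydeoxybenzoin
Product: 22 3-[2-methoxy-4-(methoxymethoxy)-3-(3-methylbut-2-enyl)phenyl]-5,7-bis(methoxymethoxy)-6-(3-methylbut-2-enyl)chromen-4-one, via enaminoketone 21 (not isolated)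
Conditions: Me2NCH(OMe)2 (5 equiv), toluene, 95 °C
Reagents that add atoms: N,N-dimethylformamide dimethyl acetal, COC(OC)N(C)C
Why: This is the standard deoxybenzoin-to-isoflavone closure, in which the acidic CH2 (C3) condenses with the amide acetal to the enaminoketone and the only free phenol adds to C2 with loss of dimethylamine (conjugate addition–elimination), while the MOM group on O5 rules out closure to the 8-prenyl isomer.

**Step 16**
Reactants: 22 the tris-MOM isoflavone
Product: 23 2'-methoxylupalbigenin (5,7-dihydroxy-3-[4-hydroxy-2-methoxy-3-(3-methylbut-2-enyl)phenyl]-6-(3-methylbut-2-enyl)chromen-4-one)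
Conditions: HCl (3 M aq.), MeOH/THF, 40 °C, stopped as soon as the last MOM ether is gone
Reagents that add atoms: none
Why: Acid-catalysed acetal exchange with methanol removes aryl MOM ethers under mild acid, and moderate temperature with short exposure should keep this ahead of protonation of the prenyl double bonds.

**Compound list**
1 | phloroglucinol | Oc1cc(O)cc(O)c1 | starting material
2 | 5-(triisopropylsilyloxy)benzene-1,3-diol | CC(C)[Si](Oc1cc(O)cc(O)c1)(C(C)C)C(C)C | intermediate
3 | [3,5-bis(methoxymethoxy)phenoxy]triisopropylsilane | CC(C)[Si](Oc1cc(OCOC)cc(OCOC)c1)(C(C)C)C(C)C | intermediate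
4 | prenyl bromide | CC(C)=CCBr | starting material
5 | [2,6-bis(methoxymethoxy)-4-(triisopropylsilyloxy)phenyl]lithium | [Li]c1c(OCOC)cc(O[Si](C(C)C)(C(C)C)C(C)C)cc1OCOC | intermediate
6 | [3,5-bis(methoxymethoxy)-4-(3-methylbut-2-enyl)phenoxy]triisopropylsilane | CC(C)[Si](Oc1cc(OCOC)c(CC=C(C)C)c(OCOC)c1)(C(C)C)C(C)C | intermediate
7 | 3,5-bis(methoxymethoxy)-4-(3-methylbut-2-enyl)phenol | COCOc1cc(O)cc(OCOC)c1CC=C(C)C | intermediate
8 | 2-iodo-3,5-bis(methoxymethoxy)-4-(3-methylbut-2-enyl)phenol | COCOc1cc(O)c(I)c(OCOC)c1CC=C(C)C | intermediate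
9 | [2-iodo-3,5-bis(methoxymethoxy)-4-(3-methylbut-2-enyl)phenoxy]triisopropylsilane | CC(C)[Si](Oc1cc(OCOC)c(CC=C(C)C)c(OCOC)c1I)(C(C)C)C(C)C | intermediate
10 | 2,4-dihydroxybenzaldehyde | O=Cc1ccc(O)cc1O | starting material
11 | 2-hydroxy-4-(methoxymethoxy)benzaldehyde | COCOc1ccc(C=O)c(O)c1 | intermediate
12 | 2-methoxy-4-(methoxymethoxy)benzaldehyde | COCOc1ccc(C=O)c(OC)c1 | intermediate
13 | [2-methoxy-4-(methoxymethoxy)phenyl]methanol | COCOc1ccc(CO)c(OC)c1 | intermediate
14 | lithium [3-lithio-2-methoxy-4-(methoxymethoxy)phenyl]methanolate | [Li]OCc1ccc(OCOC)c([Li])c1OC | intermediate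
15 | [2-methoxy-4-(methoxymethoxy)-3-(3-methylbut-2-enyl)phenyl]methanol | COCOc1ccc(CO)c(OC)c1CC=C(C)C | intermediate
16 | 2-methoxy-4-(methoxymethoxy)-3-(3-methylbut-2-enyl)benzyl methanesulfonate | COCOc1ccc(COS(C)(=O)=O)c(OC)c1CC=C(C)C | intermediate
17 | 1-(chloromethyl)-2-methoxy-4-(methoxymethoxy)-3-(3-methylbut-2-enyl)benzene | COCOc1ccc(CCl)c(OC)c1CC=C(C)C | intermediate
18 | [2-methoxy-4-(methoxymethoxy)-3-(3-methylbut-2-enyl)benzyl]zinc chloride | Cl[Zn]Cc1ccc(OCOC)c(CC=C(C)C)c1OC | intermediate
19 | 1-[4,6-bis(methoxymethoxy)-5-(3-methylbut-2-enyl)-2-(triisopropylsilyloxy)phenyl]-2-[2-methoxy-4-(methoxymethoxy)-3-(3-methylbut-2-enyl)phenyl]ethanone | CC(C)[Si](Oc1cc(OCOC)c(CC=C(C)C)c(OCOC)c1C(=O)Cc1ccc(OCOC)c(CC=C(C)C)c1OC)(C(C)C)C(C)C | intermediate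
20 | 1-[2-hydroxy-4,6-bis(methoxymethoxy)-5-(3-methylbut-2-enyl)phenyl]-2-[2-methoxy-4-(methoxymethoxy)-3-(3-methylbut-2-enyl)phenyl]ethanone | COCOc1cc(O)c(C(=O)Cc2ccc(OCOC)c(CC=C(C)C)c2OC)c(OCOC)c1CC=C(C)C | intermediate
21 | 3-(dimethylamino)-1-[2-hydroxy-4,6-bis(methoxymethoxy)-5-(3-methylbut-2-enyl)phenyl]-2-[2-methoxy-4-(methoxymethoxy)-3-(3-methylbut-2-enyl)phenyl]prop-2-en-1-one (push–pull alkene, geometry not fixed) | CN(C)C=C(C(=O)c1c(O)cc(OCOC)c(CC=C(C)C)c1OCOC)c1ccc(OCOC)c(CC=C(C)C)c1OC | intermediate
22 | 3-[2-methoxy-4-(methoxymethoxy)-3-(3-methylbut-2-enyl)phenyl]-5,7-bis(methoxymethoxy)-6-(3-methylbut-2-enyl)chromen-4-one | COCOc1cc2occ(-c3ccc(OCOC)c(CC=C(C)C)c3OC)c(=O)c2c(OCOC)c1CC=C(C)C | intermediate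
23 | 2'-methoxylupalbigenin | COc1c(-c2coc3cc(O)c(CC=C(C)C)c(O)c3c2=O)ccc(O)c1CC=C(C)C | target

**Step count**
- Total: 16 steps.
- Longest linear sequence: 10 steps (steps 1–6 or steps 7–12, followed by steps 13–16).

**Steps most likely to fail**

1. **Step 13.**
   - What may go wrong: slow oxidative addition of the electron-rich, doubly ortho-substituted iodide under CO, CO-free coupling to the diarylmethane, homocoupling of the zinc reagent, protodeiodination, and further acylation of the product enolate.
   - Fallback: the same two bonds are made one after the other, with DMF as the source of C4. It sets out from 9 and 18 and returns at 19.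
   - Iodine–lithium exchange on 9 (n-BuLi, Et2O, −78 °C) gives the aryllithium F1.
   - F1 is quenched at once with DMF to give 2,4-bis(methoxymethoxy)-3-(3-methylbut-2-enyl)-6-(triisopropylsilyloxy)benzaldehyde F2.
   - Addition of 18 to this aldehyde (MgCl2, THF, 25 °C) gives the racemic carbinol F3.
   - Oxidation with Dess–Martin periodinane (CH2Cl2, 0 °C → rt) gives 19.

2. **Step 12.**
   - What may go wrong: ionisation and oligomerisation of the electron-rich benzylic chloride on the zinc surface, and Wurtz-type dimerisation during insertion.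
   - Fallback: metal insertion is replaced by tin–lithium exchange and transmetalation. It sets out from 17 and returns at 18.
   - Freshly made 17 is consumed at −78 °C by Bu3SnLi (THF) to give the chromatographically stable benzylstannane F4.
   - n-BuLi (THF, −78 °C) converts F4 into the benzyllithium F5.
   - F5 is trapped with ZnCl2 (THF solution containing LiCl) to give 18.

3. **Step 16.**
   - What may go wrong: acid-induced cyclisation of the liberated 7-OH and 4'-OH onto the neighbouring prenyl double bonds (dimethylchroman formation), addition of HCl or water to the alkenes, and incomplete cleavage of the hindered MOM ethers.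
   - Fallback: the protecting groups are exchanged under non-acidic conditions and then removed with fluoride. It sets out from 22 and returns at 23.
   - TESOTf with 2,2'-bipyridyl (CH2Cl2, 0 °C → rt) turns the three aryl MOM ethers directly into the tris(triethylsilyl) ether F6.
   - TBAF/AcOH (THF, 0 °C) then releases 23 without any Brønsted acid strong enough to protonate the prenyl groups.

**Further compounds**
F1 | step 13 | [2,4-bis(methoxymethoxy)-3-(3-methylbut-2-enyl)-6-(triisopropylsilyloxy)phenyl]lithium | [Li]c1c(O[Si](C(C)C)(C(C)C)C(C)C)cc(OCOC)c(CC=C(C)C)c1OCOC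
F2 | step 13 | 2,4-bis(methoxymethoxy)-3-(3-methylbut-2-enyl)-6-(triisopropylsilyloxy)benzaldehyde | CC(C)[Si](Oc1cc(OCOC)c(CC=C(C)C)c(OCOC)c1C=O)(C(C)C)C(C)C
F3 | step 13 | racemic 1-[4,6-bis(methoxymethoxy)-5-(3-methylbut-2-enyl)-2-(triisopropylsilyloxy)phenyl]-2-[2-methoxy-4-(methoxymethoxy)-3-(3-methylbut-2-enyl)phenyl]ethanol | CC(C)[Si](Oc1cc(OCOC)c(CC=C(C)C)c(OCOC)c1C(O)Cc1ccc(OCOC)c(CC=C(C)C)c1OC)(C(C)C)C(C)C
F4 | step 12 | tributyl[2-methoxy-4-(methoxymethoxy)-3-(3-methylbut-2-enyl)benzyl]stannane | CCCC[Sn](CCCC)(CCCC)Cc1ccc(OCOC)c(CC=C(C)C)c1OC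
F5 | step 12 | [2-methoxy-4-(methoxymethoxy)-3-(3-methylbut-2-enyl)benzyl]lithium | [Li]Cc1ccc(OCOC)c(CC=C(C)C)c1OC
F6 | step 16 | 3-[2-methoxy-3-(3-methylbut-2-enyl)-4-(triethylsilyloxy)phenyl]-6-(3-methylbut-2-enyl)-5,7-bis(triethylsilyloxy)chromen-4-one | CC[Si](CC)(CC)Oc1cc2occ(-c3ccc(O[Si](CC)(CC)CC)c(CC=C(C)C)c3OC)c(=O)c2c(O[Si](CC)(CC)CC)c1CC=C(C)C
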